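## The problem

The target 59 is a 36-membered macrolactone: an unbranched C40 chain whose C1 carboxyl is esterified by the C35 hydroxyl, with methyl branches at C3 and C36 and nine free secondary hydroxyls at C5, C9, C13, C17, C21, C25, C27, C29 and C33. There is one ring and no unsaturation, so the difficulty lies in the chain: twelve stereocentres spread over forty carbons. Most carbinols are 1,5-related (C5/C9/C13/C17/C21/C25 and C29/C33) and cannot control one another, so each must come from a reagent, a catalyst or a purchased building block. Only the C25/C27/C29 triad (syn, anti) and the C33/C35/C36 array (anti, anti) are close enough for substrate control. Nine hydroxyls of one kind must be kept apart from the tenth (O35), which closes the ring. The free polyol lactone will not tolerate base (acyl shift from O35 to O33), and a β-hydroxy ketone at C27 is open to elimination or retro-aldol cleavage. The enabling feature is C27: the only carbinol carbon lying between two methylenes (C26, C28) that are each flanked by a further carbinol (C25, C29), i.e. an acyl dianion placed between two terminal epoxides. Everywhere else the carbon midway between two carbinols (C7, C11, C15, C19, C23, C31) is a plain methylene, so there the chain is better grown by reactions that leave no functional group behind.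

## Retrosynthesis

**Ring opening at C1–O35.** 59 comes from the nonakis-silyl lactone 58, and 58 from seco acid 56 by Yamaguchi macrolactonisation. Cutting the only heteroatom bond of the ring is preferred to any C–C ring closure: it reduces the problem to a linear chain and leaves no residual functionality. The forward step must acylate a hindered secondary hydroxyl (C35, next to the C36 branch) at high dilution. The nine other hydroxyls are masked as TBS ethers so that one acid treatment ends the synthesis.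

**End groups.** 56 is traced to 52, in which C1 is a PMB ether and O35 a benzyl ether. DDQ frees C1 (53), oxidation gives acid 55, and hydrogenolysis frees O35. Two different benzyl-type ethers are chosen so that C1 is oxidised while no secondary hydroxyl is free.

**C27 carbinol.** 52 comes from the anti-diol 51, 51 from β-hydroxy ketone 50, and 50 from dithiane 49. Putting C27 at the ketone level lets the free O29 deliver hydride (Evans–Saksena), which sets C27 anti to C29 and therefore syn to C25. The reduction needs exactly one free hydroxyl next to the ketone.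

**C26–C27 and C27–C28 (key step).** 49 is cut on both sides of C27 into epoxide 32 (C1–C26), silyl dithiane 4 and epoxide 46 (C28–C40). Cuts at C24–C25 or C29–C30 would each create a new stereocentre during fragment union; this cut joins two halves without creating one. The forward reaction must open two different terminal epoxides in a fixed order. It must also leave O25 silylated and O29 free, which the Brook relay does by itself.

**Epoxide 32 from aldehyde 30.** 32 comes by hydrolytic kinetic resolution of the C25-epimeric epoxide 31, made by methylene transfer (C25–C26) to aldehyde 30. The aldehyde is the natural end of the chain-growing cycle, so the epoxide costs two operations. The price is that the resolution discards up to half of 31; buying C25 instead is held in reserve.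

**C8–C25 by allylation and hydroformylation.** 30 is cut at C24–C25, C21–C22, C20–C21, C17–C18, C16–C17, C13–C14, C12–C13 and C9–C10. Each cycle is an asymmetric allylboration of an aldehyde (14, 18, 22, 26 giving 16, 20, 24, 28), silylation (17, 21, 25, 29) and linear hydroformylation (18, 22, 26, 30). The neighbouring option, running a dithiane relay through C7, C11, C15, C19 and C23 as well, would build the same bonds faster. It would, however, leave five dithioacetals to be reduced on one molecule and would generate the same lithiated linchpin again and again under HMPA. Allylation and hydroformylation deliver the methylenes directly and reserve the relay for C27, where the dithiane carbon is wanted as a carbinol. What is asked of the forward steps is reagent control at each new carbinol, since no neighbour can help.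

**C6–C9, first unit.** 14 comes by hydroformylation (C8–C9) of silyl ether 13, 13 from homoallylic alcohol 12, and 12 from epoxide 11 and a vinyl cuprate (C6–C7). This hands over the C5 stereocentre of 11 unchanged and enters the cycle at the aldehyde stage.

**First epoxide 11.** 11 comes from chlorohydrin 10, made by catalytic α-chlorination of aldehyde 8, which comes from (R)-citronellol 5 via PMB ether 6. Citronellol supplies C1–C6 and the C3 methyl stereocentre. Only C5 has to be created, under catalyst control.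

**Epoxide 46, C28–C33.** 46 comes by hydrolytic kinetic resolution of the epimeric epoxide 45, made by methylene transfer to aldehyde 44. 44 comes by linear hydroformylation of 43, the silyl ether of homoallylic alcohol 42. 42 comes from β-benzyloxy aldehyde 41 by chelation-controlled allylation (C32–C33), which uses the C35 ether to set C33 anti. The resolution costs at most half of 45; this is accepted because it is late only within the short arm.

**C34–C36.** 41 comes from benzyl ether 39 by ozonolysis; 39 from alcohol 38, and 38 from epoxide 37 and a vinyl cuprate (C33–C34). 37 comes from diol 35, which arises from Sharpless epoxide 34 of (E)-hept-2-en-1-ol 33 by C3-selective methyl transfer from Me3Al. The trans-epoxide geometry fixes the C35/C36 anti relationship, so no epimerisable α-methyl aldehyde is needed.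

**Linchpin.** 4 comes from 1,3-dithiane 1 and silyl chloride 2.

## Roads not taken

**Alternative 1: Baeyer–Villiger oxygen insertion.**
- Cut and key step: the ring O–C35 bond is made last. A buffered peracid converts the 35-membered carbocyclic ketone A2 into lactone A1 (identical with 58), C35 migrating with retention.
- Merits: no acylation of the hindered O35, no protecting group on O35, no oxidation-state changes at C1. The endgame would be shorter than the present one.
- Weak points: A2 has no heteroatom at which to close a 35-membered carbocycle. C35 in A2 is an α-stereocentre next to the ketone and the C36 branch, so it can epimerise. Secondary over primary migration is a preference, not a guarantee.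
- Comparison: the chosen plan offers a C35 that is never α to a carbonyl and a ring closure of a proven type. The C27 linchpin could still build the chain of A2, but the macrocyclisation problem would only be moved.

**Alternative 2: one-pot double lithiation–borylation.**
- Cut and key step: pinacol n-butylboronate A4 is homologated first by the sparteine-ligated lithio derivative of ethyl 2,4,6-triisopropylbenzoate A5 (C36–C37), then by that of the C30–C35 benzoate A6 (C35–C36). The product is the secondary boronic ester A3.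
- Merits: both stereocentres are reagent-programmed in one flask. Oxidation and benzylation of A3 would give 43, so this road reaches that point in about as many steps as steps 23–30, or one or two fewer.
- Weak points: two cryogenic carbenoid steps in sequence, the second on a secondary boronate; dependence on sparteine; it addresses two of twelve stereocentres and leaves the 1,5-polyol untouched.
- Comparison: the chosen plan fixes the anti relationship by epoxide geometry with ordinary reagents. The two approaches are compatible and A3 could replace the C30–C40 arm of 43.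

**Alternative 3: two-directional iridium double allylation.**
- Cut and key step: the C9–C21 segment is C2-symmetric. Diol A8 is dehydrogenated at both termini and allylated by an allyliridium species from allyl acetate and [Ir(cod)Cl]2 with a chiral bisphosphine. This forms C8–C9 and C21–C22 and gives diene diol A7.
- Merits: two C–C bonds and two stereocentres per operation, directly from the alcohol level and with a catalytic source of chirality. For the C9–C21 core this is more economical than the one-directional cycle of steps 9–20.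
- Weak points: the two ends of A7 are identical but must diverge (C5 is syn to C9, C25 is anti to C21, and the termini differ), which means a statistical mono-functionalisation. Each new carbinol still needs a separate protection and a one-carbon homologation, and C13/C17 of A8 must be set beforehand.
- Comparison: the chosen plan grows one end only, so no desymmetrisation is needed and each carbinol is addressed by its own reagent antipode. It pays with more operations for the core and with stoichiometric chiral boranes.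

Key step: step 34

Assumption: reagents and catalysts are named on their usual sense of induction ((5R)-imidazolidinone giving the (R)-α-chloro aldehyde; the allylborane from (+)-α-pinene adding to the Si face and that from (−)-α-pinene to the Re face of an aldehyde; (S,S)-(salen)Co(OAc) sparing the (S)-alkyloxirane); if any sense is the opposite, the antipode is used and nothing else changes.

Convention: chain carbons carry the numbers they have in 59 (C1 = lactone carbonyl carbon, C35 = ester carbinol, C40 = chain end). CIP descriptors are those of the compound named. TBS = tert-butyldimethylsilyl, PMB = 4-methoxybenzyl, Bn = benzyl, Ipc = isopinocampheyl.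

## Route

Step 1
Reactants: 1 1,3-dithiane; 2 tert-butyldimethylsilyl chloride
Product: 4 2-(tert-butyldimethylsilyl)-1,3-dithiane, via 2-lithio-1,3-dithiane 3 (not isolated)
Conditions: n-BuLi, THF, −30 °C; then 2, −78 °C → rt
Reagents that add atoms: none
Why: Corey–Seebach metalation of the dithiane C2–H followed by C-silylation; the product is the linchpin of step 34.

Step 2
Reactants: 5 (R)-citronellol
Product: 6 (R)-citronellyl PMB ether
Conditions: NaH, 4-methoxybenzyl chloride, Bu4NI (cat.), THF/DMF, 0 °C → rt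
Reagents that add atoms: 4-methoxybenzyl chloride, COc1ccc(CCl)cc1
Why: Williamson etherification of a primary alcohol; PMB is chosen for C1 because it tolerates Grignard, allylborane and organolithium reagents and hydroformylation, and is later removed by DDQ beside the C35 benzyl ether.

Step 3
Reactants: 6 (R)-citronellyl PMB ether
Product: 8 (4R)-6-(PMB-oxy)-4-methylhexanal, via ozonide 7 (not isolated)
Conditions: O3, CH2Cl2, −78 °C (stopped at first blue colour); then PPh3, −78 °C → rt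
Reagents that add atoms: ozone, [O-][O+]=O
Why: Ozonolysis with reductive work-up; the trisubstituted alkene reacts far faster than the anisyl ring at −78 °C, and C6 becomes the aldehyde whose α-carbon is C5.

Step 4
Reactants: 8 (4R)-6-(PMB-oxy)-4-methylhexanal
Product: 10 (2R,4S)-2-chloro-6-(PMB-oxy)-4-methylhexan-1-ol, via α-chloro aldehyde 9 (not isolated)
Conditions: (5R)-5-benzyl-2,2,3-trimethylimidazolidin-4-one·CF3CO2H (10 mol%), 2,3,4,5,6,6-hexachlorocyclohexa-2,4-dien-1-one, acetone, −30 °C; then NaBH4, MeOH, 0 °C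
Reagents that add atoms: 2,3,4,5,6,6-hexachlorocyclohexa-2,4-dien-1-one, O=C1C(Cl)=C(Cl)C(Cl)=C(Cl)C1(Cl)Cl
Why: Enamine-catalysed asymmetric α-chlorination of an unbranched aldehyde; the chiral amine shields one enamine face, so C5 is set by the catalyst (the C3 methyl is γ and too remote to interfere). Immediate borohydride reduction forestalls enolisation of the α-chloro aldehyde.

Step 5
Reactants: 10 (2R,4S)-2-chloro-6-(PMB-oxy)-4-methylhexan-1-ol
Product: 11 C1–C6 epoxide (5,6-epoxide)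
Conditions: KOH, EtOH/H2O, 0 °C → rt
Reagents that add atoms: none
Why: Intramolecular Williamson reaction of the chlorohydrin; the C6 alkoxide displaces chloride at C5 with inversion and gives the (S)-oxirane.

Step 6
Reactants: 11 C1–C6 epoxide
Product: 12 C1–C8 homoallylic alcohol (5-OH), (4R,6S)-8-(PMB-oxy)-6-methyloct-1-en-4-ol
Conditions: vinylmagnesium bromide, CuI (10 mol%), THF, −40 → 0 °C
Reagents that add atoms: vinylmagnesium bromide, C=C[Mg]Br
Why: Copper-catalysed SN2 opening of the terminal epoxide at its CH2 (C6), forming C6–C7; C5 is not touched and is carried over from 11.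

Step 7
Reactants: 12 C1–C8 homoallylic alcohol
Product: 13 C1–C8 alkene (5-OTBS)
Conditions: TBSOTf, 2,6-lutidine, CH2Cl2, −78 → 0 °C
Reagents that add atoms: tert-butyldimethylsilyl triflate, CC(C)(C)[Si](C)(C)OS(=O)(=O)C(F)(F)F
Why: Standard silylation of a secondary alcohol with a silyl triflate and a hindered base.

Step 8
Reactants: 13 C1–C8 alkene
Product: 14 C1–C9 aldehyde (5-OTBS)
Conditions: Rh(acac)(CO)2 (1 mol%), Xantphos (2 mol%), CO/H2 (1:1, 10 bar), toluene, 70 °C
Reagents that add atoms: carbon monoxide, [C-]#[O+]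
Why: Rhodium-catalysed hydroformylation; the wide-bite-angle diphosphine directs formylation to the terminal carbon, giving the linear aldehyde with C9 as carbonyl carbon and no α-stereocentre to lose.

Step 9
Reactants: 14 C1–C9 aldehyde
Product: 16 C1–C12 homoallylic alcohol (9-OH; 5-OTBS), via C9 borinate 15 (not isolated)
Conditions: (+)-Ipc2B(allyl) (from (−)-α-pinene, 1.3 equiv), Et2O, −100 → −78 °C; then NaOH, H2O2, 0 °C → rt
Reagents that add atoms: (+)-B-allylbis(isopinocampheyl)borane, C=CCB([C@H]1C[C@H]2C[C@@H]([C@@H]1C)C2(C)C)[C@H]1C[C@H]2C[C@@H]([C@@H]1C)C2(C)C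
Why: Brown allylboration through a closed six-membered chair transition state, forming C9–C10; the isopinocampheyl groups of the reagent from (−)-α-pinene leave only the Re face of the aldehyde open, so C9 is set by the reagent (C5 is 1,5-remote and has no say). Alkaline peroxide cleaves borinate 15 to the alcohol.

Step 10
Reactants: 16 C1–C12 homoallylic alcohol
Product: 17 C1–C12 alkene (5,9-bis-OTBS)
Conditions: TBSOTf, 2,6-lutidine, CH2Cl2, −78 → 0 °C
Reagents that add atoms: tert-butyldimethylsilyl triflate, CC(C)(C)[Si](C)(C)OS(=O)(=O)C(F)(F)F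
Why: Standard silylation of a secondary alcohol with a silyl triflate and a hindered base.

Step 11
Reactants: 17 C1–C12 alkene
Product: 18 C1–C13 aldehyde (5,9-bis-OTBS)
Conditions: Rh(acac)(CO)2 (1 mol%), Xantphos (2 mol%), CO/H2 (1:1, 10 bar), toluene, 70 °C
Reagents that add atoms: carbon monoxide, [C-]#[O+]
Why: Linear-selective rhodium-catalysed hydroformylation as in step 8; C13 becomes the carbonyl carbon.

Step 12
Reactants: 18 C1–C13 aldehyde
Product: 20 C1–C16 homoallylic alcohol (13-OH; 5,9-bis-OTBS), via C13 borinate 19 (not isolated)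
Conditions: (−)-Ipc2B(allyl) (from (+)-α-pinene, 1.3 equiv), Et2O, −100 → −78 °C; then NaOH, H2O2, 0 °C → rt
Reagents that add atoms: (−)-B-allylbis(isopinocampheyl)borane, C=CCB([C@@H]1C[C@@H]2C[C@H]([C@H]1C)C2(C)C)[C@@H]1C[C@@H]2C[C@H]([C@H]1C)C2(C)C
Why: Brown allylboration, forming C13–C14; the reagent from (+)-α-pinene adds to the Si face through the chair transition state and sets C13 under reagent control. Alkaline peroxide cleaves borinate 19.

Step 13
Reactants: 20 C1–C16 homoallylic alcohol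
Product: 21 C1–C16 alkene (5,9,13-tris-OTBS)
Conditions: TBSOTf, 2,6-lutidine, CH2Cl2, −78 → 0 °C
Reagents that add atoms: tert-butyldimethylsilyl triflate, CC(C)(C)[Si](C)(C)OS(=O)(=O)C(F)(F)F
Why: Standard silylation of a secondary alcohol with a silyl triflate and a hindered base.

Step 14
Reactants: 21 C1–C16 alkene
Product: 22 C1–C17 aldehyde (5,9,13-tris-OTBS)
Conditions: Rh(acac)(CO)2 (1 mol%), Xantphos (2 mol%), CO/H2 (1:1, 10 bar), toluene, 70 °C
Reagents that add atoms: carbon monoxide, [C-]#[O+]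
Why: Linear-selective rhodium-catalysed hydroformylation as in step 8; C17 becomes the carbonyl carbon.

Step 15
Reactants: 22 C1–C17 aldehyde
Product: 24 C1–C20 homoallylic alcohol (17-OH; 5,9,13-tris-OTBS), via C17 borinate 23 (not isolated)
Conditions: (+)-Ipc2B(allyl) (from (−)-α-pinene, 1.3 equiv), Et2O, −100 → −78 °C; then NaOH, H2O2, 0 °C → rt
Reagents that add atoms: (+)-B-allylbis(isopinocampheyl)borane, C=CCB([C@H]1C[C@H]2C[C@@H]([C@@H]1C)C2(C)C)[C@H]1C[C@H]2C[C@@H]([C@@H]1C)C2(C)C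
Why: Brown allylboration, forming C17–C18; Re-face addition by the reagent from (−)-α-pinene sets C17 under reagent control. Alkaline peroxide cleaves borinate 23.

Step 16
Reactants: 24 C1–C20 homoallylic alcohol
Product: 25 C1–C20 alkene (5,9,13,17-tetrakis-OTBS)
Conditions: TBSOTf, 2,6-lutidine, CH2Cl2, −78 → 0 °C
Reagents that add atoms: tert-butyldimethylsilyl triflate, CC(C)(C)[Si](C)(C)OS(=O)(=O)C(F)(F)F
Why: Standard silylation of a secondary alcohol with a silyl triflate and a hindered base.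

Step 17
Reactants: 25 C1–C20 alkene
Product: 26 C1–C21 aldehyde (5,9,13,17-tetrakis-OTBS)
Conditions: Rh(acac)(CO)2 (1 mol%), Xantphos (2 mol%), CO/H2 (1:1, 10 bar), toluene, 70 °C
Reagents that add atoms: carbon monoxide, [C-]#[O+]
Why: Linear-selective rhodium-catalysed hydroformylation as in step 8; C21 becomes the carbonyl carbon.

Step 18
Reactants: 26 C1–C21 aldehyde
Product: 28 C1–C24 homoallylic alcohol (21-OH; 5,9,13,17-tetrakis-OTBS), via C21 borinate 27 (not isolated)
Conditions: (−)-Ipc2B(allyl) (from (+)-α-pinene, 1.3 equiv), Et2O, −100 → −78 °C; then NaOH, H2O2, 0 °C → rt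
Reagents that add atoms: (−)-B-allylbis(isopinocampheyl)borane, C=CCB([C@@H]1C[C@@H]2C[C@H]([C@H]1C)C2(C)C)[C@@H]1C[C@@H]2C[C@H]([C@H]1C)C2(C)C
Why: Brown allylboration, forming C21–C22; Si-face addition by the reagent from (+)-α-pinene sets C21 under reagent control. Alkaline peroxide cleaves borinate 27.

Step 19
Reactants: 28 C1–C24 homoallylic alcohol
Product: 29 C1–C24 alkene (5,9,13,17,21-pentakis-OTBS)
Conditions: TBSOTf, 2,6-lutidine, CH2Cl2, −78 → 0 °C
Reagents that add atoms: tert-butyldimethylsilyl triflate, CC(C)(C)[Si](C)(C)OS(=O)(=O)C(F)(F)F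
Why: Standard silylation of a secondary alcohol with a silyl triflate and a hindered base.

Step 20
Reactants: 29 C1–C24 alkene
Product: 30 C1–C25 aldehyde (5,9,13,17,21-pentakis-OTBS)
Conditions: Rh(acac)(CO)2 (1 mol%), Xantphos (2 mol%), CO/H2 (1:1, 10 bar), toluene, 70 °C
Reagents that add atoms: carbon monoxide, [C-]#[O+]
Why: Linear-selective rhodium-catalysed hydroformylation as in step 8; C25 becomes the carbonyl carbon.

Step 21
Reactants: 30 C1–C25 aldehyde
Product: 31 C1–C26 epoxide as both C25 epimers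
Conditions: trimethylsulfonium iodide, n-BuLi, THF, −10 °C → rt
Reagents that add atoms: trimethylsulfonium iodide, C[S+](C)C.[I-]
Why: Corey–Chaykovsky methylene transfer: the sulfonium ylide adds to the aldehyde and the betaine closes to the terminal epoxide, forming C25–C26. No control at C25 is expected or needed, since the next step sorts the epimers.

Step 22
Reactants: 31 C1–C26 epoxide as both C25 epimers
Product: 32 C1–C26 epoxide, (25S)
Conditions: (S,S)-(salen)Co(OAc) (2 mol%), H2O (0.55 equiv), THF, 0 °C → rt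
Reagents that add atoms: none
Why: Jacobsen hydrolytic kinetic resolution: the chiral cobalt salen complex hydrolyses the (25R)-epoxide to its diol and leaves the (25S)-epoxide. Selection is catalyst-controlled, and the diol is removed by chromatography.

Step 23
Reactants: 33 (E)-hept-2-en-1-ol
Product: 34 [(2R,3R)-3-butyloxiran-2-yl]methanol
Conditions: Ti(OiPr)4 (5 mol%), D-(−)-diethyl tartrate (6 mol%), t-BuOOH, 4 Å sieves, CH2Cl2, −20 °C
Reagents that add atoms: tert-butyl hydroperoxide, CC(C)(C)OO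
Why: Sharpless asymmetric epoxidation; the titanium tartrate complex delivers oxygen to one face of the allylic alcohol (D-tartrate gives the 2R,3R epoxide of an E-allylic alcohol), setting C35 and the trans geometry.

Step 24
Reactants: 34 [(2R,3R)-3-butyloxiran-2-yl]methanol
Product: 35 (2S,3S)-3-methylheptane-1,2-diol
Conditions: Me3Al (3 equiv), hexane/CH2Cl2, 0 °C → rt
Reagents that add atoms: trimethylaluminium, C[Al](C)C
Why: Aluminium alkoxide-directed opening of a 2,3-epoxy alcohol: methyl is delivered to C3 (C36) with inversion, so the trans epoxide gives the anti methyl/hydroxyl pair (C36/C35) and the 1,2-diol.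

Step 25
Reactants: 35 (2S,3S)-3-methylheptane-1,2-diol
Product: 37 (2S)-2-[(2S)-hexan-2-yl]oxirane, via primary tosylate 36 (not isolated)
Conditions: NaH, N-tosylimidazole, THF, 0 °C → rt
Reagents that add atoms: none
Why: Selective sulfonylation of the primary alkoxide and Williamson closure; C35 is retained because substitution takes place at C34.

Step 26
Reactants: 37 (2S)-2-[(2S)-hexan-2-yl]oxirane
Product: 38 (4R,5S)-5-methylnon-1-en-4-ol
Conditions: vinylmagnesium bromide, CuI (10 mol%), THF, −40 → 0 °C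
Reagents that add atoms: vinylmagnesium bromide, C=C[Mg]Br
Why: Copper-catalysed SN2 opening of a terminal epoxide at its CH2 (C34), forming C33–C34; no stereocentre is involved.

Step 27
Reactants: 38 (4R,5S)-5-methylnon-1-en-4-ol
Product: 39 (4R,5S)-4-(benzyloxy)-5-methylnon-1-ene
Conditions: NaH, benzyl bromide, Bu4NI (cat.), THF/DMF, 0 °C → rt
Reagents that add atoms: benzyl bromide, BrCc1ccccc1
Why: Williamson benzylation; the benzyl ether marks O35 as the one oxygen to be freed by hydrogenolysis and provides the chelating group for step 29.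

Step 28
Reactants: 39 (4R,5S)-4-(benzyloxy)-5-methylnon-1-ene
Product: 41 (3R,4S)-3-(benzyloxy)-4-methyloctanal, via ozonide 40 (not isolated)
Conditions: O3, CH2Cl2, −78 °C; then PPh3, −78 °C → rt
Reagents that add atoms: ozone, [O-][O+]=O
Why: Ozonolysis of the terminal alkene with reductive work-up gives the β-benzyloxy aldehyde (C33) without touching the stereocentres.

Step 29
Reactants: 41 (3R,4S)-3-(benzyloxy)-4-methyloctanal
Product: 42 (4S,6R,7S)-6-(benzyloxy)-7-methylundec-1-en-4-ol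
Conditions: TiCl4, CH2Cl2, −78 °C; then allyltrimethylsilane, −78 °C
Reagents that add atoms: allyltrimethylsilane, C=CC[Si](C)(C)C
Why: Chelation-controlled Hosomi–Sakurai allylation: TiCl4 bridges the aldehyde and β-benzyloxy oxygens in a six-membered chelate, and the allylsilane adds to the face opposite the C35 substituent. C33 is thereby set anti to C35.

Step 30
Reactants: 42 (4S,6R,7S)-6-(benzyloxy)-7-methylundec-1-en-4-ol
Product: 43 C30–C40 alkene (33-OTBS; 35-OBn)
Conditions: TBSOTf, 2,6-lutidine, CH2Cl2, −78 → 0 °C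
Reagents that add atoms: tert-butyldimethylsilyl triflate, CC(C)(C)[Si](C)(C)OS(=O)(=O)C(F)(F)F
Why: Standard silylation of a secondary alcohol with a silyl triflate and a hindered base.

Step 31
Reactants: 43 C30–C40 alkene
Product: 44 C29–C40 aldehyde
Conditions: Rh(acac)(CO)2 (1 mol%), Xantphos (2 mol%), CO/H2 (1:1, 10 bar), toluene, 70 °C
Reagents that add atoms: carbon monoxide, [C-]#[O+]
Why: Rhodium-catalysed hydroformylation; the wide-bite-angle diphosphine directs formylation to the terminal carbon, giving the linear aldehyde with C29 as carbonyl carbon.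

Step 32
Reactants: 44 C29–C40 aldehyde
Product: 45 C28–C40 epoxide as both C29 epimers
Conditions: trimethylsulfonium iodide, n-BuLi, THF, −10 °C → rt
Reagents that add atoms: trimethylsulfonium iodide, C[S+](C)C.[I-]
Why: Corey–Chaykovsky methylene transfer: the sulfonium ylide adds to the aldehyde and the betaine closes to the terminal epoxide. No control at C29 is expected or needed, since the next step sorts the epimers.

Step 33
Reactants: 45 C28–C40 epoxide as both C29 epimers
Product: 46 C28–C40 epoxide, (29S)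
Conditions: (S,S)-(salen)Co(OAc) (2 mol%), H2O (0.55 equiv), THF, 0 °C → rt
Reagents that add atoms: none
Why: Jacobsen hydrolytic kinetic resolution: the chiral cobalt salen complex hydrolyses the (29R)-epoxide to its diol and leaves the (29S)-epoxide. Selection is catalyst-controlled, and the diol is removed by chromatography.

Step 34
Reactants: 4 2-(tert-butyldimethylsilyl)-1,3-dithiane; 32 C1–C26 epoxide; 46 C28–C40 epoxide
Product: 49 C1–C40 dithiane (C27 dithiane; 29-OH; 25-OTBS), via lithiated silyl dithiane 47 (not isolated), via C25 lithium alkoxide 48 (not isolated)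
Conditions: 4 (1.05 equiv), t-BuLi, Et2O, −78 → −45 °C; 32, Et2O, −78 → −25 °C; then 46 (1.1 equiv), HMPA/THF, −78 → 0 °C
Reagents that add atoms: none
Why: Anion relay chemistry: 47 attacks the unsubstituted carbon C26 of 32 (SN2) and gives alkoxide 48, which is stable in ether because the carbon-to-oxygen silyl shift needs a polar donor solvent. Adding 46 with HMPA triggers the 1,4-Brook rearrangement through a pentacoordinate silicate; silicon passes from C27 to O25 and the dithiane-stabilised C27 carbanion is regenerated. This anion opens 46 at C28, again the unsubstituted oxirane carbon, forming C27–C28 and leaving O29 as the only free hydroxyl. The closest known reaction type is the solvent-triggered three-component coupling of a 2-silyl-1,3-dithiane with two different terminal epoxides. No ring is closed and no stereocentre is created: C25 and C29 arrive in the epoxides and are retained because both openings occur at CH2. The step needs terminal regioselectivity, which monosubstituted oxiranes flanked by unbranched methylenes (C24, C30) secure, and a strict order of events, which the ether-then-HMPA switch secures. 32 and 46 carry only silyl and benzyl-type ethers and no acidic hydrogen, so the relay anion has no other partner.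

Step 35
Reactants: 49 C1–C40 dithiane
Product: 50 C1–C40 β-hydroxy ketone (27-oxo; 29-OH)
Conditions: Hg(ClO4)2, CaCO3, THF/H2O (5:1), 0 °C
Reagents that add atoms: water, O
Why: Thiophilic metal-assisted hydrolysis of the dithioacetal; divalent mercury binds sulfur and water delivers the carbonyl oxygen. The carbonate buffer protects the silyl ethers and the β-hydroxy ketone from acid.

Step 36
Reactants: 50 C1–C40 β-hydroxy ketone
Product: 51 C1–C40 27,29-anti diol
Conditions: Me4NBH(OAc)3, MeCN/AcOH (1:1), −30 °C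
Reagents that add atoms: none
Why: Evans–Saksena reduction: the C29 hydroxyl exchanges with acetate on boron and the alkoxy-diacetoxyborohydride delivers hydride intramolecularly through a chair transition state. This gives the 27,29-anti diol; C27 is thereby syn to C25, as the target requires.

Step 37
Reactants: 51 C1–C40 27,29-anti diol
Product: 52 C1–C40 nonakis-TBS ether (1-OPMB; 35-OBn)
Conditions: TBSOTf, 2,6-lutidine, CH2Cl2, −78 → 0 °C
Reagents that add atoms: tert-butyldimethylsilyl triflate, CC(C)(C)[Si](C)(C)OS(=O)(=O)C(F)(F)F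
Why: Exhaustive silylation of the two secondary hydroxyls with the reactive silyl triflate; all nine future free hydroxyls now carry the same group.

Step 38
Reactants: 52 C1–C40 nonakis-TBS ether
Product: 53 C1 primary alcohol
Conditions: DDQ, CH2Cl2/pH 7 buffer, 0 °C
Reagents that add atoms: none
Why: Oxidative cleavage of the electron-rich PMB ether through a charge-transfer complex and hydrolysis of the oxocarbenium ion; the plain benzyl ether at O35 and the silyl ethers are much slower.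

Step 39
Reactants: 53 C1 primary alcohol
Product: 55 C1 carboxylic acid, via C1 aldehyde 54 (not isolated)
Conditions: TEMPO (cat.), PhI(OAc)2, CH2Cl2/H2O (2:1), rt
Reagents that add atoms: water, O
Why: Oxoammonium-mediated oxidation of the primary alcohol to the aldehyde and, through its hydrate, to the acid; no other hydroxyl is free at this stage.

Step 40
Reactants: 55 C1 carboxylic acid
Product: 56 seco acid (35-OH)
Conditions: H2 (1 atm), Pd(OH)2/C, EtOAc, rt
Reagents that add atoms: none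
Why: Hydrogenolysis of the single benzyl ether; silyl ethers and the acid are unaffected, and sulfur left the molecule in step 35.

Step 41
Reactants: 56 seco acid
Product: 58 nonakis-TBS macrolactone, via mixed anhydride 57 (not isolated)
Conditions: 2,4,6-trichlorobenzoyl chloride, Et3N, THF, rt; then slow addition to DMAP, toluene, 80 °C (high dilution)
Reagents that add atoms: none
Why: Yamaguchi macrolactonisation: the mixed anhydride is attacked by DMAP at the less hindered carbonyl and the acylpyridinium is trapped by O35. Closure is an acyl substitution forming the 36-membered ring, with retention at C35.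

Step 42
Reactants: 58 nonakis-TBS macrolactone
Product: 59 target macrolactone
Conditions: HF·pyridine, pyridine/THF, 0 °C → rt
Reagents that add atoms: none
Why: Fluoride-driven cleavage of all nine silyl ethers under buffered acidic conditions, which avoids the base-induced acyl shift from O35 to O33.

## Compound list

1 | 1,3-dithiane | C1CSCSC1 | starting material
2 | tert-butyldimethylsilyl chloride | CC(C)(C)[Si](C)(C)Cl | starting material
3 | 2-lithio-1,3-dithiane (not isolated) | [Li]C1SCCCS1 | intermediate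
4 | 2-(tert-butyldimethylsilyl)-1,3-dithiane | CC(C)(C)[Si](C)(C)C1SCCCS1 | intermediate
5 | (R)-citronellol, (3R)-3,7-dimethyloct-6-en-1-ol | OCC[C@H](C)CCC=C(C)C | starting material
6 | 1-({[(3R)-3,7-dimethyloct-6-en-1-yl]oxy}methyl)-4-methoxybenzene | COc1ccc(COCC[C@H](C)CCC=C(C)C)cc1 | intermediate
7 | 3-[(3R)-5-(PMB-oxy)-3-methylpentyl]-5,5-dimethyl-1,2,4-trioxolane, both ring epimers (not isolated) | COc1ccc(COCC[C@H](C)CCC2OOC(C)(C)O2)cc1 | intermediate
8 | (4R)-6-[(4-methoxybenzyl)oxy]-4-methylhexanal | COc1ccc(COCC[C@H](C)CCC=O)cc1 | intermediate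
9 | (2R,4S)-2-chloro-6-[(4-methoxybenzyl)oxy]-4-methylhexanal (not isolated) | COc1ccc(COCC[C@H](C)C[C@@H](Cl)C=O)cc1 | intermediate
10 | (2R,4S)-2-chloro-6-[(4-methoxybenzyl)oxy]-4-methylhexan-1-ol | COc1ccc(COCC[C@H](C)C[C@@H](Cl)CO)cc1 | intermediate
11 | C1–C6 epoxide, (2S)-2-[(2S)-4-[(4-methoxybenzyl)oxy]-2-methylbutyl]oxirane | C1[C@@H](O1)C[C@@H](C)CCOCc1ccc(OC)cc1 | intermediate
12 | (4R,6S)-8-[(4-methoxybenzyl)oxy]-6-methyloct-1-en-4-ol (C1–C8; 5-OH) | C=CC[C@@H](O)C[C@@H](C)CCOCc1ccc(OC)cc1 | intermediate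
13 | tert-butyl({(4R,6S)-8-[(4-methoxybenzyl)oxy]-6-methyloct-1-en-4-yl}oxy)dimethylsilane (C1–C8; 5-OTBS) | C=CC[C@@H](O[Si](C)(C)C(C)(C)C)C[C@@H](C)CCOCc1ccc(OC)cc1 | intermediate
14 | (5R,7S)-5-(TBS-oxy)-9-(PMB-oxy)-7-methylnonanal (C1–C9) | O=CCCC[C@@H](O[Si](C)(C)C(C)(C)C)C[C@@H](C)CCOCc1ccc(OC)cc1 | intermediate
15 | O-bis(isopinocampheyl)boryl derivative of 16, Ipc groups from (−)-α-pinene (C9 borinate, not isolated) | C=CC[C@@H](OB([C@H]1C[C@H]2C[C@@H]([C@@H]1C)C2(C)C)[C@H]1C[C@H]2C[C@@H]([C@@H]1C)C2(C)C)CCC[C@@H](O[Si](C)(C)C(C)(C)C)C[C@@H](C)CCOCc1ccc(OC)cc1 | intermediate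
16 | (4S,8R,10S)-8-(TBS-oxy)-12-(PMB-oxy)-10-methyldodec-1-en-4-ol (C1–C12; 9-OH) | C=CC[C@@H](O)CCC[C@@H](O[Si](C)(C)C(C)(C)C)C[C@@H](C)CCOCc1ccc(OC)cc1 | intermediate
17 | (4S,8R,10S)-4,8-bis(TBS-oxy)-12-(PMB-oxy)-10-methyldodec-1-ene (C1–C12) | C=CC[C@@H](O[Si](C)(C)C(C)(C)C)CCC[C@@H](O[Si](C)(C)C(C)(C)C)C[C@@H](C)CCOCc1ccc(OC)cc1 | intermediate
18 | (5S,9R,11S)-5,9-bis(TBS-oxy)-13-(PMB-oxy)-11-methyltridecanal (C1–C13) | O=CCCC[C@@H](O[Si](C)(C)C(C)(C)C)CCC[C@@H](O[Si](C)(C)C(C)(C)C)C[C@@H](C)CCOCc1ccc(OC)cc1 | intermediate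
19 | O-bis(isopinocampheyl)boryl derivative of 20, Ipc groups from (+)-α-pinene (C13 borinate, not isolated) | C=CC[C@H](OB([C@@H]1C[C@@H]2C[C@H]([C@H]1C)C2(C)C)[C@@H]1C[C@@H]2C[C@H]([C@H]1C)C2(C)C)CCC[C@@H](O[Si](C)(C)C(C)(C)C)CCC[C@@H](O[Si](C)(C)C(C)(C)C)C[C@@H](C)CCOCc1ccc(OC)cc1 | intermediate
20 | (4R,8R,12R,14S)-8,12-bis(TBS-oxy)-16-(PMB-oxy)-14-methylhexadec-1-en-4-ol (C1–C16; 13-OH) | C=CC[C@H](O)CCC[C@@H](O[Si](C)(C)C(C)(C)C)CCC[C@@H](O[Si](C)(C)C(C)(C)C)C[C@@H](C)CCOCc1ccc(OC)cc1 | intermediate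
21 | (4R,8R,12R,14S)-4,8,12-tris(TBS-oxy)-16-(PMB-oxy)-14-methylhexadec-1-ene (C1–C16) | C=CC[C@H](O[Si](C)(C)C(C)(C)C)CCC[C@@H](O[Si](C)(C)C(C)(C)C)CCC[C@@H](O[Si](C)(C)C(C)(C)C)C[C@@H](C)CCOCc1ccc(OC)cc1 | intermediate
22 | (5R,9R,13R,15S)-5,9,13-tris(TBS-oxy)-17-(PMB-oxy)-15-methylheptadecanal (C1–C17) | O=CCCC[C@H](O[Si](C)(C)C(C)(C)C)CCC[C@@H](O[Si](C)(C)C(C)(C)C)CCC[C@@H](O[Si](C)(C)C(C)(C)C)C[C@@H](C)CCOCc1ccc(OC)cc1 | intermediate
23 | O-bis(isopinocampheyl)boryl derivative of 24, Ipc groups from (−)-α-pinene (C17 borinate, not isolated) | C=CC[C@@H](OB([C@H]1C[C@H]2C[C@@H]([C@@H]1C)C2(C)C)[C@H]1C[C@H]2C[C@@H]([C@@H]1C)C2(C)C)CCC[C@H](O[Si](C)(C)C(C)(C)C)CCC[C@@H](O[Si](C)(C)C(C)(C)C)CCC[C@@H](O[Si](C)(C)C(C)(C)C)C[C@@H](C)CCOCc1ccc(OC)cc1 | intermediate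
24 | (4S,8S,12R,16R,18S)-8,12,16-tris(TBS-oxy)-20-(PMB-oxy)-18-methylicos-1-en-4-ol (C1–C20; 17-OH) | C=CC[C@@H](O)CCC[C@H](O[Si](C)(C)C(C)(C)C)CCC[C@@H](O[Si](C)(C)C(C)(C)C)CCC[C@@H](O[Si](C)(C)C(C)(C)C)C[C@@H](C)CCOCc1ccc(OC)cc1 | intermediate
25 | (4S,8R,12R,16R,18S)-4,8,12,16-tetrakis(TBS-oxy)-20-(PMB-oxy)-18-methylicos-1-ene (C1–C20) | C=CC[C@@H](O[Si](C)(C)C(C)(C)C)CCC[C@H](O[Si](C)(C)C(C)(C)C)CCC[C@@H](O[Si](C)(C)C(C)(C)C)CCC[C@@H](O[Si](C)(C)C(C)(C)C)C[C@@H](C)CCOCc1ccc(OC)cc1 | intermediate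
26 | (5S,9R,13R,17R,19S)-5,9,13,17-tetrakis(TBS-oxy)-21-(PMB-oxy)-19-methylhenicosanal (C1–C21) | O=CCCC[C@@H](O[Si](C)(C)C(C)(C)C)CCC[C@H](O[Si](C)(C)C(C)(C)C)CCC[C@@H](O[Si](C)(C)C(C)(C)C)CCC[C@@H](O[Si](C)(C)C(C)(C)C)C[C@@H](C)CCOCc1ccc(OC)cc1 | intermediate
27 | O-bis(isopinocampheyl)boryl derivative of 28, Ipc groups from (+)-α-pinene (C21 borinate, not isolated) | C=CC[C@H](OB([C@@H]1C[C@@H]2C[C@H]([C@H]1C)C2(C)C)[C@@H]1C[C@@H]2C[C@H]([C@H]1C)C2(C)C)CCC[C@@H](O[Si](C)(C)C(C)(C)C)CCC[C@H](O[Si](C)(C)C(C)(C)C)CCC[C@@H](O[Si](C)(C)C(C)(C)C)CCC[C@@H](O[Si](C)(C)C(C)(C)C)C[C@@H](C)CCOCc1ccc(OC)cc1 | intermediate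
28 | (4R,8R,12S,16R,20R,22S)-8,12,16,20-tetrakis(TBS-oxy)-24-(PMB-oxy)-22-methyltetracos-1-en-4-ol (C1–C24; 21-OH) | C=CC[C@H](O)CCC[C@@H](O[Si](C)(C)C(C)(C)C)CCC[C@H](O[Si](C)(C)C(C)(C)C)CCC[C@@H](O[Si](C)(C)C(C)(C)C)CCC[C@@H](O[Si](C)(C)C(C)(C)C)C[C@@H](C)CCOCc1ccc(OC)cc1 | intermediate
29 | (4R,8S,12S,16R,20R,22S)-4,8,12,16,20-pentakis(TBS-oxy)-24-(PMB-oxy)-22-methyltetracos-1-ene (C1–C24) | C=CC[C@H](O[Si](C)(C)C(C)(C)C)CCC[C@@H](O[Si](C)(C)C(C)(C)C)CCC[C@H](O[Si](C)(C)C(C)(C)C)CCC[C@@H](O[Si](C)(C)C(C)(C)C)CCC[C@@H](O[Si](C)(C)C(C)(C)C)C[C@@H](C)CCOCc1ccc(OC)cc1 | intermediate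
30 | (5R,9S,13S,17R,21R,23S)-5,9,13,17,21-pentakis(TBS-oxy)-25-(PMB-oxy)-23-methylpentacosanal (C1–C25) | O=CCCC[C@H](O[Si](C)(C)C(C)(C)C)CCC[C@@H](O[Si](C)(C)C(C)(C)C)CCC[C@H](O[Si](C)(C)C(C)(C)C)CCC[C@@H](O[Si](C)(C)C(C)(C)C)CCC[C@@H](O[Si](C)(C)C(C)(C)C)C[C@@H](C)CCOCc1ccc(OC)cc1 | intermediate
31 | (3S,5R,9R,13S,17R,21S) C1–C26 epoxide, both epimers at C25: 25,26-epoxide, 5,9,13,17,21-pentakis-OTBS, 3-methyl, 1-OPMB | C1C(O1)CCC[C@H](O[Si](C)(C)C(C)(C)C)CCC[C@@H](O[Si](C)(C)C(C)(C)C)CCC[C@H](O[Si](C)(C)C(C)(C)C)CCC[C@@H](O[Si](C)(C)C(C)(C)C)CCC[C@@H](O[Si](C)(C)C(C)(C)C)C[C@@H](C)CCOCc1ccc(OC)cc1 | intermediate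
32 | (3S,5R,9R,13S,17R,21S,25S) C1–C26 epoxide: 25,26-epoxide, 5,9,13,17,21-pentakis-OTBS, 3-methyl, 1-OPMB | C1[C@@H](O1)CCC[C@H](O[Si](C)(C)C(C)(C)C)CCC[C@@H](O[Si](C)(C)C(C)(C)C)CCC[C@H](O[Si](C)(C)C(C)(C)C)CCC[C@@H](O[Si](C)(C)C(C)(C)C)CCC[C@@H](O[Si](C)(C)C(C)(C)C)C[C@@H](C)CCOCc1ccc(OC)cc1 | intermediate
33 | (E)-hept-2-en-1-ol | CCCC/C=C/CO | starting material
34 | [(2R,3R)-3-butyloxiran-2-yl]methanol | CCCC[C@H]1O[C@@H]1CO | intermediate
35 | (2S,3S)-3-methylheptane-1,2-diol | CCCC[C@H](C)[C@H](O)CO | intermediate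
36 | (2S,3S)-2-hydroxy-3-methylheptyl 4-methylbenzenesulfonate, as its sodium alkoxide (not isolated) | CCCC[C@H](C)[C@H](O)COS(=O)(=O)c1ccc(C)cc1 | intermediate
37 | (2S)-2-[(2S)-hexan-2-yl]oxirane | CCCC[C@H](C)[C@H]1CO1 | intermediate
38 | (4R,5S)-5-methylnon-1-en-4-ol | CCCC[C@H](C)[C@H](O)CC=C | intermediate
39 | (4R,5S)-4-(benzyloxy)-5-methylnon-1-ene | CCCC[C@H](C)[C@H](OCc1ccccc1)CC=C | intermediate
40 | 3-[(2R,3S)-2-(benzyloxy)-3-methylheptyl]-1,2,4-trioxolane, both ring epimers (not isolated) | CCCC[C@H](C)[C@H](OCc1ccccc1)CC1OOCO1 | intermediate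
41 | (3R,4S)-3-(benzyloxy)-4-methyloctanal | CCCC[C@H](C)[C@H](OCc1ccccc1)CC=O | intermediate
42 | (4S,6R,7S)-6-(benzyloxy)-7-methylundec-1-en-4-ol | CCCC[C@H](C)[C@H](OCc1ccccc1)C[C@@H](O)CC=C | intermediate
43 | (4S,6R,7S)-6-(benzyloxy)-4-(TBS-oxy)-7-methylundec-1-ene | CCCC[C@H](C)[C@H](OCc1ccccc1)C[C@@H](O[Si](C)(C)C(C)(C)C)CC=C | intermediate
44 | (5S,7R,8S)-7-(benzyloxy)-5-(TBS-oxy)-8-methyldodecanal | CCCC[C@H](C)[C@H](OCc1ccccc1)C[C@@H](O[Si](C)(C)C(C)(C)C)CCCC=O | intermediate
45 | 2-[(4S,6R,7S)-6-(benzyloxy)-4-(TBS-oxy)-7-methylundecyl]oxirane, both epimers at the oxirane carbon (C29) | CCCC[C@H](C)[C@H](OCc1ccccc1)C[C@@H](O[Si](C)(C)C(C)(C)C)CCCC1CO1 | intermediate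
46 | C28–C40 epoxide, (2S)-2-[(4S,6R,7S)-6-(benzyloxy)-4-(TBS-oxy)-7-methylundecyl]oxirane | CCCC[C@H](C)[C@H](OCc1ccccc1)C[C@@H](O[Si](C)(C)C(C)(C)C)CCC[C@H]1CO1 | intermediate
47 | 2-lithio-2-(tert-butyldimethylsilyl)-1,3-dithiane (not isolated) | CC(C)(C)[Si](C)(C)C1([Li])SCCCS1 | intermediate
48 | (3S,5R,9R,13S,17R,21S,25S) C25 lithium alkoxide carrying the 2-TBS-dithiane at C27: 5,9,13,17,21-pentakis-OTBS, 1-OPMB (not isolated) | CC(C)(C)[Si](C)(C)C1(SCCCS1)C[C@@H]([O-])CCC[C@H](O[Si](C)(C)C(C)(C)C)CCC[C@@H](O[Si](C)(C)C(C)(C)C)CCC[C@H](O[Si](C)(C)C(C)(C)C)CCC[C@@H](O[Si](C)(C)C(C)(C)C)CCC[C@@H](O[Si](C)(C)C(C)(C)C)C[C@@H](C)CCOCc1ccc(OC)cc1.[Li+] | intermediate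
49 | (3S,5R,9R,13S,17S,21R,25S,29S,33S,35R,36S)-35-(benzyloxy)-5,9,13,17,21,25,33-heptakis(TBS-oxy)-1-(PMB-oxy)-3,36-dimethyltetracontan-29-ol with a 1,3-dithiane at C27 (C27 = dithiane C2) | CCCC[C@H](C)[C@H](OCc1ccccc1)C[C@@H](O[Si](C)(C)C(C)(C)C)CCC[C@H](O)CC1(SCCCS1)C[C@@H](O[Si](C)(C)C(C)(C)C)CCC[C@H](O[Si](C)(C)C(C)(C)C)CCC[C@@H](O[Si](C)(C)C(C)(C)C)CCC[C@H](O[Si](C)(C)C(C)(C)C)CCC[C@@H](O[Si](C)(C)C(C)(C)C)CCC[C@@H](O[Si](C)(C)C(C)(C)C)C[C@@H](C)CCOCc1ccc(OC)cc1 | intermediate
50 | (3S,5R,9R,13S,17S,21R,25S,29S,33S,35R,36S)-35-(benzyloxy)-29-hydroxy-5,9,13,17,21,25,33-heptakis(TBS-oxy)-1-(PMB-oxy)-3,36-dimethyltetracontan-27-one | CCCC[C@H](C)[C@H](OCc1ccccc1)C[C@@H](O[Si](C)(C)C(C)(C)C)CCC[C@H](O)CC(=O)C[C@@H](O[Si](C)(C)C(C)(C)C)CCC[C@H](O[Si](C)(C)C(C)(C)C)CCC[C@@H](O[Si](C)(C)C(C)(C)C)CCC[C@H](O[Si](C)(C)C(C)(C)C)CCC[C@@H](O[Si](C)(C)C(C)(C)C)CCC[C@@H](O[Si](C)(C)C(C)(C)C)C[C@@H](C)CCOCc1ccc(OC)cc1 | intermediate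
51 | (3S,5R,9R,13S,17S,21R,25S,27R,29S,33S,35R,36S)-35-(benzyloxy)-5,9,13,17,21,25,33-heptakis(TBS-oxy)-1-(PMB-oxy)-3,36-dimethyltetracontane-27,29-diol | CCCC[C@H](C)[C@H](OCc1ccccc1)C[C@@H](O[Si](C)(C)C(C)(C)C)CCC[C@H](O)C[C@@H](O)C[C@@H](O[Si](C)(C)C(C)(C)C)CCC[C@H](O[Si](C)(C)C(C)(C)C)CCC[C@@H](O[Si](C)(C)C(C)(C)C)CCC[C@H](O[Si](C)(C)C(C)(C)C)CCC[C@@H](O[Si](C)(C)C(C)(C)C)CCC[C@@H](O[Si](C)(C)C(C)(C)C)C[C@@H](C)CCOCc1ccc(OC)cc1 | intermediate
52 | (3S,5R,9R,13S,17S,21R,25S,27S,29S,33S,35R,36S)-35-(benzyloxy)-5,9,13,17,21,25,27,29,33-nonakis(TBS-oxy)-1-(PMB-oxy)-3,36-dimethyltetracontane | CCCC[C@H](C)[C@H](OCc1ccccc1)C[C@@H](O[Si](C)(C)C(C)(C)C)CCC[C@H](O[Si](C)(C)C(C)(C)C)C[C@@H](O[Si](C)(C)C(C)(C)C)C[C@@H](O[Si](C)(C)C(C)(C)C)CCC[C@H](O[Si](C)(C)C(C)(C)C)CCC[C@@H](O[Si](C)(C)C(C)(C)C)CCC[C@H](O[Si](C)(C)C(C)(C)C)CCC[C@@H](O[Si](C)(C)C(C)(C)C)CCC[C@@H](O[Si](C)(C)C(C)(C)C)C[C@@H](C)CCOCc1ccc(OC)cc1 | intermediate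
53 | (3S,5R,9R,13S,17S,21R,25S,27S,29S,33S,35R,36S)-35-(benzyloxy)-5,9,13,17,21,25,27,29,33-nonakis(TBS-oxy)-3,36-dimethyltetracontan-1-ol | CCCC[C@H](C)[C@H](OCc1ccccc1)C[C@@H](O[Si](C)(C)C(C)(C)C)CCC[C@H](O[Si](C)(C)C(C)(C)C)C[C@@H](O[Si](C)(C)C(C)(C)C)C[C@@H](O[Si](C)(C)C(C)(C)C)CCC[C@H](O[Si](C)(C)C(C)(C)C)CCC[C@@H](O[Si](C)(C)C(C)(C)C)CCC[C@H](O[Si](C)(C)C(C)(C)C)CCC[C@@H](O[Si](C)(C)C(C)(C)C)CCC[C@@H](O[Si](C)(C)C(C)(C)C)C[C@@H](C)CCO | intermediate
54 | (3R,5R,9R,13S,17S,21R,25S,27S,29S,33S,35R,36S)-35-(benzyloxy)-5,9,13,17,21,25,27,29,33-nonakis(TBS-oxy)-3,36-dimethyltetracontanal (not isolated) | CCCC[C@H](C)[C@H](OCc1ccccc1)C[C@@H](O[Si](C)(C)C(C)(C)C)CCC[C@H](O[Si](C)(C)C(C)(C)C)C[C@@H](O[Si](C)(C)C(C)(C)C)C[C@@H](O[Si](C)(C)C(C)(C)C)CCC[C@H](O[Si](C)(C)C(C)(C)C)CCC[C@@H](O[Si](C)(C)C(C)(C)C)CCC[C@H](O[Si](C)(C)C(C)(C)C)CCC[C@@H](O[Si](C)(C)C(C)(C)C)CCC[C@@H](O[Si](C)(C)C(C)(C)C)C[C@@H](C)CC=O | intermediate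
55 | (3R,5R,9R,13S,17S,21R,25S,27S,29S,33S,35R,36S)-35-(benzyloxy)-5,9,13,17,21,25,27,29,33-nonakis(TBS-oxy)-3,36-dimethyltetracontanoic acid | CCCC[C@H](C)[C@H](OCc1ccccc1)C[C@@H](O[Si](C)(C)C(C)(C)C)CCC[C@H](O[Si](C)(C)C(C)(C)C)C[C@@H](O[Si](C)(C)C(C)(C)C)C[C@@H](O[Si](C)(C)C(C)(C)C)CCC[C@H](O[Si](C)(C)C(C)(C)C)CCC[C@@H](O[Si](C)(C)C(C)(C)C)CCC[C@H](O[Si](C)(C)C(C)(C)C)CCC[C@@H](O[Si](C)(C)C(C)(C)C)CCC[C@@H](O[Si](C)(C)C(C)(C)C)C[C@@H](C)CC(=O)O | intermediate
56 | (3R,5R,9R,13S,17S,21R,25S,27S,29S,33S,35R,36S)-35-hydroxy-5,9,13,17,21,25,27,29,33-nonakis(TBS-oxy)-3,36-dimethyltetracontanoic acid (seco acid) | CCCC[C@H](C)[C@H](O)C[C@@H](O[Si](C)(C)C(C)(C)C)CCC[C@H](O[Si](C)(C)C(C)(C)C)C[C@@H](O[Si](C)(C)C(C)(C)C)C[C@@H](O[Si](C)(C)C(C)(C)C)CCC[C@H](O[Si](C)(C)C(C)(C)C)CCC[C@@H](O[Si](C)(C)C(C)(C)C)CCC[C@H](O[Si](C)(C)C(C)(C)C)CCC[C@@H](O[Si](C)(C)C(C)(C)C)CCC[C@@H](O[Si](C)(C)C(C)(C)C)C[C@@H](C)CC(=O)O | intermediate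
57 | mixed anhydride of 56 with 2,4,6-trichlorobenzoic acid (not isolated) | CCCC[C@H](C)[C@H](O)C[C@@H](O[Si](C)(C)C(C)(C)C)CCC[C@H](O[Si](C)(C)C(C)(C)C)C[C@@H](O[Si](C)(C)C(C)(C)C)C[C@@H](O[Si](C)(C)C(C)(C)C)CCC[C@H](O[Si](C)(C)C(C)(C)C)CCC[C@@H](O[Si](C)(C)C(C)(C)C)CCC[C@H](O[Si](C)(C)C(C)(C)C)CCC[C@@H](O[Si](C)(C)C(C)(C)C)CCC[C@@H](O[Si](C)(C)C(C)(C)C)C[C@@H](C)CC(=O)OC(=O)c1c(Cl)cc(Cl)cc1Cl | intermediate
58 | (4R,6R,10R,14S,18S,22R,26S,28S,30S,34S,36R)-36-[(2S)-hexan-2-yl]-6,10,14,18,22,26,28,30,34-nonakis(TBS-oxy)-4-methyl-1-oxacyclohexatriacontan-2-one | CCCC[C@H](C)[C@H]1C[C@@H](O[Si](C)(C)C(C)(C)C)CCC[C@H](O[Si](C)(C)C(C)(C)C)C[C@@H](O[Si](C)(C)C(C)(C)C)C[C@@H](O[Si](C)(C)C(C)(C)C)CCC[C@H](O[Si](C)(C)C(C)(C)C)CCC[C@@H](O[Si](C)(C)C(C)(C)C)CCC[C@H](O[Si](C)(C)C(C)(C)C)CCC[C@@H](O[Si](C)(C)C(C)(C)C)CCC[C@@H](O[Si](C)(C)C(C)(C)C)C[C@@H](C)CC(=O)O1 | intermediate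
59 | (4R,6R,10R,14S,18S,22R,26S,28S,30S,34S,36R)-36-[(2S)-hexan-2-yl]-6,10,14,18,22,26,28,30,34-nonahydroxy-4-methyl-1-oxacyclohexatriacontan-2-one (CNP0225459.2) | CCCC[C@H](C)[C@H]1C[C@@H](O)CCC[C@H](O)C[C@@H](O)C[C@@H](O)CCC[C@H](O)CCC[C@@H](O)CCC[C@H](O)CCC[C@@H](O)CCC[C@@H](O)C[C@@H](C)CC(=O)O1 | target

## Step count and least certain steps

Total: 42 steps. Longest linear sequence: 30 steps (5 to 59; steps 2–22 and 34–42). The route to 46 (steps 23–33) and the linchpin (step 1) are side branches.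

**Step 34 (key step).** What may go wrong: silyl migration may start before 46 is present, so that the relay anion consumes a second molecule of 32. The second alkylation, between a crowded tertiary dithiane anion and a long-chain epoxide, may also be slow enough for the anion to be protonated. The fallback separates the two alkylations. It sets out from 32, which is opened with 2-lithio-1,3-dithiane 3 to give the C1–C27 dithianyl carbinol F1. Silylation with TBSOTf gives its 25-O-TBS ether F2. Deprotonation of F2 (t-BuLi, HMPA/THF, −78 °C) and addition of 46 return to 49.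

**Step 9.** What may go wrong: incomplete facial selectivity in the allylboration. The minor C9 epimer is a 1,5-diastereomer that cannot be expected to separate, and the same leak recurs in steps 12, 15 and 18, so it accumulates along the chain. The fallback buys the stereocentre instead of creating it. It sets out from 13.
- Ozonolysis with NaBH4 work-up gives the C1–C7 primary alcohol F3.
- I2, PPh3 and imidazole give the C7 iodide F4.
- Magnesium in THF gives the Grignard reagent F5, which with CuI (cat.) opens (S)-epichlorohydrin at its oxirane CH2 and gives the C1–C10 chlorohydrin F6.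
- K2CO3 in MeOH closes the C9–C10 epoxide F7.
- Vinylmagnesium bromide with CuI (cat.) opens F7 at C10 and returns to 16.

**Step 22.** What may go wrong: the resolution discards at least half of a twenty-step intermediate, and with a long, lipophilic substrate the discrimination between the C25 epimers may be incomplete, leaving (25R)-epoxide in the product. The fallback buys C25. It sets out from 29. Cross-metathesis with (S)-but-3-ene-1,2-diol (second-generation Hoveyda–Grubbs catalyst, CH2Cl2, 40 °C) gives the E-configured ene-diol F8. Diimide reduction (2-nitrobenzenesulfonylhydrazide, Et3N) gives the saturated 25,26-diol F9. NaH and N-tosylimidazole then close the epoxide and return to 32.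

**Step 4.** What may go wrong: the α-chloro aldehyde may enolise before reduction, or catalyst control may be incomplete, either of which erodes the configuration at C5. The fallback replaces asymmetric catalysis by resolution. It sets out from 8. Chlorination with an achiral amine salt (pyrrolidine·CF3CO2H, N-chlorosuccinimide) and borohydride reduction give the C5-epimeric chlorohydrin F10. KOH gives the C5-epimeric epoxide F11. Hydrolytic kinetic resolution with (S,S)-(salen)Co(OAc) removes the (5R)-epimer as its diol and returns to 11.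

**Step 32.** What may go wrong: the basic ylide may enolise the unbranched aldehyde, leading to aldol self-condensation instead of methylene transfer. The fallback goes through an alkene. It sets out from 44. Wittig methylenation (Ph3P=CH2) gives the terminal alkene F12. Epoxidation with m-chloroperbenzoic acid returns to the epimeric epoxide 45, which enters step 33 unchanged.

## Further compounds

F1 | step 34 | C1–C27 dithianyl carbinol: 2-substituted 1,3-dithiane at C27, 25-OH, 5,9,13,17,21-pentakis-OTBS, 1-OPMB | C1(SCCCS1)C[C@@H](O)CCC[C@H](O[Si](C)(C)C(C)(C)C)CCC[C@@H](O[Si](C)(C)C(C)(C)C)CCC[C@H](O[Si](C)(C)C(C)(C)C)CCC[C@@H](O[Si](C)(C)C(C)(C)C)CCC[C@@H](O[Si](C)(C)C(C)(C)C)C[C@@H](C)CCOCc1ccc(OC)cc1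
F2 | step 34 | 25-O-TBS ether of F1 | C1(SCCCS1)C[C@@H](O[Si](C)(C)C(C)(C)C)CCC[C@H](O[Si](C)(C)C(C)(C)C)CCC[C@@H](O[Si](C)(C)C(C)(C)C)CCC[C@H](O[Si](C)(C)C(C)(C)C)CCC[C@@H](O[Si](C)(C)C(C)(C)C)CCC[C@@H](O[Si](C)(C)C(C)(C)C)C[C@@H](C)CCOCc1ccc(OC)cc1
F3 | step 9 | (3S,5S)-3-(TBS-oxy)-7-(PMB-oxy)-5-methylheptan-1-ol (C1–C7 alcohol) | OCC[C@@H](O[Si](C)(C)C(C)(C)C)C[C@@H](C)CCOCc1ccc(OC)cc1
F4 | step 9 | tert-butyl({(3S,5S)-1-iodo-7-[(4-methoxybenzyl)oxy]-5-methylheptan-3-yl}oxy)dimethylsilane (C7 iodide) | ICC[C@@H](O[Si](C)(C)C(C)(C)C)C[C@@H](C)CCOCc1ccc(OC)cc1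
F5 | step 9 | [(3S,5S)-3-(TBS-oxy)-7-(PMB-oxy)-5-methylheptyl]magnesium iodide | I[Mg]CC[C@@H](O[Si](C)(C)C(C)(C)C)C[C@@H](C)CCOCc1ccc(OC)cc1
F6 | step 9 | (2S,6R,8S)-1-chloro-6-(TBS-oxy)-10-(PMB-oxy)-8-methyldecan-2-ol (C1–C10 chlorohydrin) | ClC[C@@H](O)CCC[C@@H](O[Si](C)(C)C(C)(C)C)C[C@@H](C)CCOCc1ccc(OC)cc1
F7 | step 9 | (3S,5R,9S) C1–C10 epoxide: 9,10-epoxide, 5-OTBS, 3-methyl, 1-OPMB | C1[C@@H](O1)CCC[C@@H](O[Si](C)(C)C(C)(C)C)C[C@@H](C)CCOCc1ccc(OC)cc1
F8 | step 22 | (3S,5R,9R,13R,17S,21R,23E,25S)-5,9,13,17,21-pentakis(TBS-oxy)-1-(PMB-oxy)-3-methylhexacos-23-ene-25,26-diol | OC[C@@H](O)/C=C/C[C@H](O[Si](C)(C)C(C)(C)C)CCC[C@@H](O[Si](C)(C)C(C)(C)C)CCC[C@H](O[Si](C)(C)C(C)(C)C)CCC[C@@H](O[Si](C)(C)C(C)(C)C)CCC[C@@H](O[Si](C)(C)C(C)(C)C)C[C@@H](C)CCOCc1ccc(OC)cc1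
F9 | step 22 | (3S,5R,9R,13S,17R,21S,25S)-5,9,13,17,21-pentakis(TBS-oxy)-1-(PMB-oxy)-3-methylhexacosane-25,26-diol | OC[C@@H](O)CCC[C@H](O[Si](C)(C)C(C)(C)C)CCC[C@@H](O[Si](C)(C)C(C)(C)C)CCC[C@H](O[Si](C)(C)C(C)(C)C)CCC[C@@H](O[Si](C)(C)C(C)(C)C)CCC[C@@H](O[Si](C)(C)C(C)(C)C)C[C@@H](C)CCOCc1ccc(OC)cc1
F10 | step 4 | (4S)-2-chloro-6-(PMB-oxy)-4-methylhexan-1-ol, both C2 epimers | COc1ccc(COCC[C@H](C)CC(Cl)CO)cc1
F11 | step 4 | 2-[(2S)-4-(PMB-oxy)-2-methylbutyl]oxirane, both epimers at the oxirane carbon | C1C(O1)C[C@@H](C)CCOCc1ccc(OC)cc1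
F12 | step 32 | (6S,8R,9S)-8-(benzyloxy)-6-(TBS-oxy)-9-methyltridec-1-ene | CCCC[C@H](C)[C@H](OCc1ccccc1)C[C@@H](O[Si](C)(C)C(C)(C)C)CCCC=C
A1 | alternative 1 | nonakis-TBS 36-membered macrolactone (identical with 58) | CCCC[C@H](C)[C@H]1C[C@@H](O[Si](C)(C)C(C)(C)C)CCC[C@H](O[Si](C)(C)C(C)(C)C)C[C@@H](O[Si](C)(C)C(C)(C)C)C[C@@H](O[Si](C)(C)C(C)(C)C)CCC[C@H](O[Si](C)(C)C(C)(C)C)CCC[C@@H](O[Si](C)(C)C(C)(C)C)CCC[C@H](O[Si](C)(C)C(C)(C)C)CCC[C@@H](O[Si](C)(C)C(C)(C)C)CCC[C@@H](O[Si](C)(C)C(C)(C)C)C[C@@H](C)CC(=O)O1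
A2 | alternative 1 | nonakis-TBS 35-membered carbocyclic ketone (C1 carbonyl bonded to C2 and C35) | CCCC[C@H](C)[C@H]1C[C@@H](O[Si](C)(C)C(C)(C)C)CCC[C@H](O[Si](C)(C)C(C)(C)C)C[C@@H](O[Si](C)(C)C(C)(C)C)C[C@@H](O[Si](C)(C)C(C)(C)C)CCC[C@H](O[Si](C)(C)C(C)(C)C)CCC[C@@H](O[Si](C)(C)C(C)(C)C)CCC[C@H](O[Si](C)(C)C(C)(C)C)CCC[C@@H](O[Si](C)(C)C(C)(C)C)CCC[C@@H](O[Si](C)(C)C(C)(C)C)C[C@@H](C)CC1=O
A3 | alternative 2 | 2-[(4R,6R,7S)-4-(TBS-oxy)-7-methylundec-1-en-6-yl]-4,4,5,5-tetramethyl-1,3,2-dioxaborolane (C30–C40 boronic ester at C35) | CCCC[C@H](C)[C@H](B1OC(C)(C)C(C)(C)O1)C[C@@H](O[Si](C)(C)C(C)(C)C)CC=C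
A4 | alternative 2 | 2-butyl-4,4,5,5-tetramethyl-1,3,2-dioxaborolane | CCCCB1OC(C)(C)C(C)(C)O1
A5 | alternative 2 | ethyl 2,4,6-triisopropylbenzoate | CCOC(=O)c1c(C(C)C)cc(C(C)C)cc1C(C)C
A6 | alternative 2 | (3S)-3-(TBS-oxy)hex-5-en-1-yl 2,4,6-triisopropylbenzoate (C30–C35 benzoate) | C=CC[C@H](O[Si](C)(C)C(C)(C)C)CCOC(=O)c1c(C(C)C)cc(C(C)C)cc1C(C)C
A7 | alternative 3 | (4R,8R,12R,16R)-8,12-bis(TBS-oxy)nonadeca-1,18-diene-4,16-diol (C6–C24) | C=CC[C@H](O)CCC[C@@H](O[Si](C)(C)C(C)(C)C)CCC[C@H](O[Si](C)(C)C(C)(C)C)CCC[C@@H](O)CC=C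
A8 | alternative 3 | (5R,9R)-5,9-bis(TBS-oxy)tridecane-1,13-diol (C9–C21) | OCCCC[C@@H](O[Si](C)(C)C(C)(C)C)CCC[C@H](O[Si](C)(C)C(C)(C)C)CCCCO
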